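**Retrosynthetic overview**

1. Target ⇒ last-step fluoride removal of four silyl ethers from the fully silylated C18 aryl ketone. No ring is formed anywhere; the phloroglucinol ring is bought intact.
2. C6=C7 (Z) ⇒ Wittig union of fragment A (aryl keto-aldehyde, C1–C6) with the ylide of fragment B (C7–C18 phosphonium salt).
3. Fragment B ⇒ C12=C13 (Z) by Wittig of a 4-silyloxy-(E)-enal with the (Z)-hex-3-enyl ylide (fragment C); C10=C11 (E) by formyl-ylide homologation of an α-silyloxy aldehyde.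
4. C9 (R) ⇒ ketoreductase reduction of achiral ethyl 4-(benzyloxy)-3-oxobutanoate, the only stereocentre-forming event that is kept.
5. Fragment A ⇒ ortho-lithiated tris-MOM phloroglucinol plus the Weinreb amide of hept-6-enoic acid, then MOM-to-TBS exchange and alkene cleavage.

Abbreviations: TBS = tert-butyldimethylsilyl; MOM = methoxymethyl.

Assumption: the carbinol is (9R) as read from the SMILES, and an (R)-selective ketoreductase for 1 is taken from a commercial screening panel.

**Steps**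

Step 1
Reactants: 1 ethyl 4-(benzyloxy)-3-oxobutanoate
Product: 2 ethyl (3R)-4-(benzyloxy)-3-hydroxybutanoate
Conditions: ketoreductase (R-selective, NADPH-dependent carbonyl reductase, EC 1.1.1 class), NADP+ (cat.), i-PrOH (10 vol%), KH2PO4/K2HPO4 buffer pH 7.0, 30 °C
Reagents that add atoms: none
Why: Enzymatic asymmetric ketone reduction in which the ketoreductase delivers hydride from NADPH to the Si face of the prochiral β-keto ester, setting the only stereocentre (future C9) as R in high ee, with isopropanol recycling the cofactor.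

Step 2
Reactants: 2 ethyl (3R)-4-(benzyloxy)-3-hydroxybutanoate
Product: 3 ethyl (3R)-4-(benzyloxy)-3-[(tert-butyldimethylsilyl)oxy]butanoate
Conditions: TBSCl, imidazole, DMF, rt
Reagents that add atoms: tert-butyldimethylsilyl chloride, CC(C)(C)[Si](C)(C)Cl
Why: Imidazole-promoted silylation of an unhindered secondary alcohol is routine and breaks no bond at the stereocentre.

Step 3
Reactants: 3 ethyl (3R)-4-(benzyloxy)-3-[(tert-butyldimethylsilyl)oxy]butanoate
Product: 4 ethyl (3R)-3-[(tert-butyldimethylsilyl)oxy]-4-hydroxybutanoate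
Conditions: H2 (1 atm), 10% Pd/C, EtOAc, rt; crude product used at once
Reagents that add atoms: none
Why: Catalytic hydrogenolysis of the benzyl ether is done here because no alkene is yet present, and the neutral conditions avoid lactonisation and silyl migration.

Step 4
Reactants: 4 ethyl (3R)-3-[(tert-butyldimethylsilyl)oxy]-4-hydroxybutanoate
Product: 5 ethyl (3R)-3-[(tert-butyldimethylsilyl)oxy]-4-oxobutanoate
Conditions: Dess–Martin periodinane, CH2Cl2, 0 °C to rt
Reagents that add atoms: none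
Why: Dess–Martin oxidation is near-neutral, so the α-silyloxy aldehyde forms without epimerisation or β-elimination.

Step 5
Reactants: 5 ethyl (3R)-3-[(tert-butyldimethylsilyl)oxy]-4-oxobutanoate; 6 (triphenylphosphoranylidene)acetaldehyde
Product: 7 ethyl (3R,4E)-3-[(tert-butyldimethylsilyl)oxy]-6-oxohex-4-enoate
Conditions: 6 (1.3 equiv), toluene, 70 °C
Reagents that add atoms: none
Why: Wittig olefination with a stabilised formyl ylide needs no base, attacks only the aldehyde and gives the (E)-enal under thermodynamic control, so the adjacent stereocentre is kept.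

Step 6
Reactants: 8 (Z)-hex-3-en-1-ol
Product: 9 (Z)-1-iodohex-3-ene
Conditions: PPh3, imidazole, I2, CH2Cl2, 0 °C to rt
Reagents that add atoms: iodine, [I][I]
Why: Appel-type iodination converts the primary alcohol to the iodide by SN2 displacement of the oxyphosphonium group without touching the Z alkene.

Step 7
Reactants: 9 (Z)-1-iodohex-3-ene
Product: 10 [(Z)-hex-3-en-1-yl]triphenylphosphonium iodide (fragment C)
Conditions: PPh3, MeCN, reflux
Reagents that add atoms: triphenylphosphine, c1ccc(cc1)P(c1ccccc1)c1ccccc1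
Why: SN2 quaternisation of triphenylphosphine by a primary iodide gives the crystalline Wittig salt.

Step 8
Reactants: 10 [(Z)-hex-3-en-1-yl]triphenylphosphonium iodide; 7 ethyl (3R,4E)-3-[(tert-butyldimethylsilyl)oxy]-6-oxohex-4-enoate
Product: 12 ethyl (3R,4E,6Z,9Z)-3-[(tert-butyldimethylsilyl)oxy]dodeca-4,6,9-trienoate, via hexenylidene ylide 11 (not isolated)
Conditions: 10, NaN(SiMe3)2, THF, −78 to 0 °C; then 7, −78 °C to rt
Reagents that add atoms: none
Why: Z-selective Wittig reaction of a salt-free non-stabilised ylide with the enal at low temperature (kinetic cis-oxaphosphetane) builds the new Z alkene while the E-enal geometry and the stereocentre are untouched.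

Step 9
Reactants: 12 ethyl (3R,4E,6Z,9Z)-3-[(tert-butyldimethylsilyl)oxy]dodeca-4,6,9-trienoate
Product: 14 (3R,4E,6Z,9Z)-3-[(tert-butyldimethylsilyl)oxy]dodeca-4,6,9-trien-1-ol, via trienal 13 (not isolated)
Conditions: i-Bu2AlH (2.5 equiv), CH2Cl2, −78 to −20 °C; aq. potassium sodium tartrate work-up
Reagents that add atoms: none
Why: Hydride reduction of the ester by excess i-Bu2AlH runs through the aldehyde to the primary alcohol, and the triene and allylic silyl ether are inert at low temperature.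

Step 10
Reactants: 14 (3R,4E,6Z,9Z)-3-[(tert-butyldimethylsilyl)oxy]dodeca-4,6,9-trien-1-ol
Product: 15 tert-butyl{[(3R,4E,6Z,9Z)-1-iodododeca-4,6,9-trien-3-yl]oxy}dimethylsilane
Conditions: PPh3, imidazole, I2 (premixed, PPh3 in slight excess), CH2Cl2, 0 °C, dark
Reagents that add atoms: iodine, [I][I]
Why: Appel-type iodination at the primary carbon by SN2, with the phosphine–iodine adduct preformed so that no free iodine can isomerise the E,Z-diene.

Step 11
Reactants: 15 tert-butyl{[(3R,4E,6Z,9Z)-1-iodododeca-4,6,9-trien-3-yl]oxy}dimethylsilane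
Product: 16 {(3R,4E,6Z,9Z)-3-[(tert-butyldimethylsilyl)oxy]dodeca-4,6,9-trien-1-yl}triphenylphosphonium iodide (fragment B)
Conditions: PPh3 (3 equiv), i-Pr2NEt (0.1 equiv), MeCN, 60 °C, dark
Reagents that add atoms: triphenylphosphine, c1ccc(cc1)P(c1ccccc1)c1ccccc1
Why: SN2 quaternisation of triphenylphosphine by the primary iodide under mild heating, with a trace of amine to scavenge acid, preserves the triene and the allylic silyl ether.

Step 12
Reactants: 17 phloroglucinol
Product: 18 1,3,5-tris(methoxymethoxy)benzene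
Conditions: NaH, MOMCl, DMF, 0 °C to rt
Reagents that add atoms: chloromethyl methyl ether, COCCl
Why: Williamson-type O-alkylation of the phenoxides gives the tris-acetal, whose oxygens direct the later ortho-lithiation.

Step 13
Reactants: 19 hept-6-enoic acid
Product: 21 N-methoxy-N-methylhept-6-enamide, via acyl imidazolide 20 (not isolated)
Conditions: 1,1'-carbonyldiimidazole, CH2Cl2, rt; then MeNHOMe·HCl, rt
Reagents that add atoms: N,O-dimethylhydroxylamine hydrochloride, CNOC.Cl
Why: Carbonyldiimidazole activation followed by aminolysis gives the Weinreb amide, an acylating agent that stops at mono-addition.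

Step 14
Reactants: 18 1,3,5-tris(methoxymethoxy)benzene; 21 N-methoxy-N-methylhept-6-enamide
Product: 23 1-[2,4,6-tris(methoxymethoxy)phenyl]hept-6-en-1-one, via aryllithium 22 (not isolated)
Conditions: 18, n-BuLi, THF, 0 °C; then 21, −78 to 0 °C; H2O quench
Reagents that add atoms: none
Why: Directed ortho-metalation between two MOM ethers gives the aryllithium, which adds once to the Weinreb amide through a chelated tetrahedral adduct and releases the hindered aryl ketone on quench.

Step 15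
Reactants: 23 1-[2,4,6-tris(methoxymethoxy)phenyl]hept-6-en-1-one
Product: 24 1-(2,4,6-trihydroxyphenyl)hept-6-en-1-one
Conditions: HCl (3 M), MeOH, 50 °C
Reagents that add atoms: none
Why: Acid-catalysed acetal methanolysis removes the MOM groups while only a terminal alkene and a ketone are present, so no acid is needed once the acid-labile dienol exists.

Step 16
Reactants: 24 1-(2,4,6-trihydroxyphenyl)hept-6-en-1-one
Product: 25 1-{2,4,6-tris[(tert-butyldimethylsilyl)oxy]phenyl}hept-6-en-1-one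
Conditions: TBSCl, imidazole, DMAP (cat.), DMF, rt to 40 °C
Reagents that add atoms: tert-butyldimethylsilyl chloride, CC(C)(C)[Si](C)(C)Cl
Why: Exhaustive phenol silylation installs fluoride-labile groups that tolerate ylides and can be removed at the end together with the carbinol silyl ether.

Step 17
Reactants: 25 1-{2,4,6-tris[(tert-butyldimethylsilyl)oxy]phenyl}hept-6-en-1-one
Product: 27 6-oxo-6-{2,4,6-tris[(tert-butyldimethylsilyl)oxy]phenyl}hexanal (fragment A), via vicinal diol 26 (not isolated)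
Conditions: OsO4 (2 mol%), NaIO4, 2,6-lutidine, 1,4-dioxane/H2O (3:1), rt
Reagents that add atoms: osmium tetroxide, O=[Os](=O)(=O)=O; sodium periodate, [Na+].[O-]I(=O)(=O)=O
Why: Lemieux–Johnson oxidative cleavage (osmylation then periodate glycol cleavage, buffered by lutidine) cuts only the terminal alkene, and the racemic diol carbon formed in passing is destroyed in the same flask.

Step 18
Reactants: 16 {(3R,4E,6Z,9Z)-3-[(tert-butyldimethylsilyl)oxy]dodeca-4,6,9-trien-1-yl}triphenylphosphonium iodide; 27 6-oxo-6-{2,4,6-tris[(tert-butyldimethylsilyl)oxy]phenyl}hexanal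
Product: 29 (6Z,9R,10E,12Z,15Z)-9-[(tert-butyldimethylsilyl)oxy]-1-{2,4,6-tris[(tert-butyldimethylsilyl)oxy]phenyl}octadeca-6,10,12,15-tetraen-1-one, via trienyl ylide 28 (not isolated)
Conditions: 16, NaN(SiMe3)2, THF, −78 °C; then 27, −78 to −20 °C, dark
Reagents that add atoms: none
Why: Z-selective Wittig reaction of the non-stabilised ylide with the aldehyde is chemoselective because the di-ortho-substituted aryl ketone is too hindered to react, so it sets the 6Z alkene and joins the fragments without touching C9.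

Step 19
Reactants: 29 (6Z,9R,10E,12Z,15Z)-9-[(tert-butyldimethylsilyl)oxy]-1-{2,4,6-tris[(tert-butyldimethylsilyl)oxy]phenyl}octadeca-6,10,12,15-tetraen-1-one
Product: 30 (6Z,9R,10E,12Z,15Z)-9-hydroxy-1-(2,4,6-trihydroxyphenyl)octadeca-6,10,12,15-tetraen-1-one
Conditions: Bu4NF/AcOH (1:1, 6 equiv), THF, 0 °C to rt, dark, argon
Reagents that add atoms: none
Why: Acetic-acid-buffered fluoride desilylation cleaves the three aryl and one allylic silyl ethers without acid or strong base, leaving the dienol stereocentre and all four alkene geometries intact.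

**Compound list**

1 | ethyl 4-(benzyloxy)-3-oxobutanoate | CCOC(=O)CC(=O)COCc1ccccc1 | starting material
2 | ethyl (3R)-4-(benzyloxy)-3-hydroxybutanoate | CCOC(=O)C[C@@H](O)COCc1ccccc1 | intermediate
3 | ethyl (3R)-4-(benzyloxy)-3-[(tert-butyldimethylsilyl)oxy]butanoate | CCOC(=O)C[C@@H](O[Si](C)(C)C(C)(C)C)COCc1ccccc1 | intermediate
4 | ethyl (3R)-3-[(tert-butyldimethylsilyl)oxy]-4-hydroxybutanoate | CCOC(=O)C[C@@H](O[Si](C)(C)C(C)(C)C)CO | intermediate
5 | ethyl (3R)-3-[(tert-butyldimethylsilyl)oxy]-4-oxobutanoate | CCOC(=O)C[C@@H](O[Si](C)(C)C(C)(C)C)C=O | intermediate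
6 | (triphenylphosphoranylidene)acetaldehyde | O=CC=P(c1ccccc1)(c1ccccc1)c1ccccc1 | starting material
7 | ethyl (3R,4E)-3-[(tert-butyldimethylsilyl)oxy]-6-oxohex-4-enoate | CCOC(=O)C[C@@H](O[Si](C)(C)C(C)(C)C)/C=C/C=O | intermediate
8 | (Z)-hex-3-en-1-ol | CC/C=C\CCO | starting material
9 | (Z)-1-iodohex-3-ene | CC/C=C\CCI | intermediate
10 | [(Z)-hex-3-en-1-yl]triphenylphosphonium iodide (fragment C) | CC/C=C\CC[P+](c1ccccc1)(c1ccccc1)c1ccccc1.[I-] | intermediate
11 | [(Z)-hex-3-en-1-ylidene]triphenylphosphorane (not isolated) | CC/C=C\CC=P(c1ccccc1)(c1ccccc1)c1ccccc1 | intermediate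
12 | ethyl (3R,4E,6Z,9Z)-3-[(tert-butyldimethylsilyl)oxy]dodeca-4,6,9-trienoate | CC/C=C\C/C=C\C=C\[C@H](O[Si](C)(C)C(C)(C)C)CC(=O)OCC | intermediate
13 | (3R,4E,6Z,9Z)-3-[(tert-butyldimethylsilyl)oxy]dodeca-4,6,9-trienal (not isolated) | CC/C=C\C/C=C\C=C\[C@H](O[Si](C)(C)C(C)(C)C)CC=O | intermediate
14 | (3R,4E,6Z,9Z)-3-[(tert-butyldimethylsilyl)oxy]dodeca-4,6,9-trien-1-ol | CC/C=C\C/C=C\C=C\[C@H](O[Si](C)(C)C(C)(C)C)CCO | intermediate
15 | tert-butyl{[(3R,4E,6Z,9Z)-1-iodododeca-4,6,9-trien-3-yl]oxy}dimethylsilane | CC/C=C\C/C=C\C=C\[C@H](O[Si](C)(C)C(C)(C)C)CCI | intermediate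
16 | {(3R,4E,6Z,9Z)-3-[(tert-butyldimethylsilyl)oxy]dodeca-4,6,9-trien-1-yl}triphenylphosphonium iodide (fragment B) | CC/C=C\C/C=C\C=C\[C@H](O[Si](C)(C)C(C)(C)C)CC[P+](c1ccccc1)(c1ccccc1)c1ccccc1.[I-] | intermediate
17 | phloroglucinol (benzene-1,3,5-triol) | Oc1cc(O)cc(O)c1 | starting material
18 | 1,3,5-tris(methoxymethoxy)benzene | COCOc1cc(OCOC)cc(OCOC)c1 | intermediate
19 | hept-6-enoic acid | C=CCCCCC(=O)O | starting material
20 | 1-(1H-imidazol-1-yl)hept-6-en-1-one (not isolated) | C=CCCCCC(=O)n1ccnc1 | intermediate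
21 | N-methoxy-N-methylhept-6-enamide | C=CCCCCC(=O)N(C)OC | intermediate
22 | [2,4,6-tris(methoxymethoxy)phenyl]lithium (not isolated) | [Li]c1c(OCOC)cc(OCOC)cc1OCOC | intermediate
23 | 1-[2,4,6-tris(methoxymethoxy)phenyl]hept-6-en-1-one | C=CCCCCC(=O)c1c(OCOC)cc(OCOC)cc1OCOC | intermediate
24 | 1-(2,4,6-trihydroxyphenyl)hept-6-en-1-one | C=CCCCCC(=O)c1c(O)cc(O)cc1O | intermediate
25 | 1-{2,4,6-tris[(tert-butyldimethylsilyl)oxy]phenyl}hept-6-en-1-one | C=CCCCCC(=O)c1c(O[Si](C)(C)C(C)(C)C)cc(O[Si](C)(C)C(C)(C)C)cc1O[Si](C)(C)C(C)(C)C | intermediate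
26 | 6,7-dihydroxy-1-{2,4,6-tris[(tert-butyldimethylsilyl)oxy]phenyl}heptan-1-one (racemic, not isolated) | OCC(O)CCCCC(=O)c1c(O[Si](C)(C)C(C)(C)C)cc(O[Si](C)(C)C(C)(C)C)cc1O[Si](C)(C)C(C)(C)C | intermediate
27 | 6-oxo-6-{2,4,6-tris[(tert-butyldimethylsilyl)oxy]phenyl}hexanal (fragment A) | O=CCCCCC(=O)c1c(O[Si](C)(C)C(C)(C)C)cc(O[Si](C)(C)C(C)(C)C)cc1O[Si](C)(C)C(C)(C)C | intermediate
28 | {(3R,4E,6Z,9Z)-3-[(tert-butyldimethylsilyl)oxy]dodeca-4,6,9-trien-1-ylidene}triphenylphosphorane (not isolated) | CC/C=C\C/C=C\C=C\[C@H](O[Si](C)(C)C(C)(C)C)CC=P(c1ccccc1)(c1ccccc1)c1ccccc1 | intermediate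
29 | (6Z,9R,10E,12Z,15Z)-9-[(tert-butyldimethylsilyl)oxy]-1-{2,4,6-tris[(tert-butyldimethylsilyl)oxy]phenyl}octadeca-6,10,12,15-tetraen-1-one | CC/C=C\C/C=C\C=C\[C@H](O[Si](C)(C)C(C)(C)C)C/C=C\CCCCC(=O)c1c(O[Si](C)(C)C(C)(C)C)cc(O[Si](C)(C)C(C)(C)C)cc1O[Si](C)(C)C(C)(C)C | intermediate
30 | (6Z,9R,10E,12Z,15Z)-9-hydroxy-1-(2,4,6-trihydroxyphenyl)octadeca-6,10,12,15-tetraen-1-one | CC/C=C\C/C=C\C=C\[C@H](O)C/C=C\CCCCC(=O)c1c(O)cc(O)cc1O | target

**Step count and risks**

Total steps: 19. Longest linear sequence: 11 steps (1–5, 8–11, 18, 19, from 1 to 30).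

Step 5 is at risk because the formyl ylide reacts slowly and the enal product can be homologated a second time, while the aldehyde 5 is prone to β-elimination on long heating. The fallback sets out from 5 and comes back at 12, replacing steps 5 and 8. Takai iodo-olefination of 5 (CHI3, CrCl2, THF, 0 °C) gives ethyl (3R,4E)-3-[(tert-butyldimethylsilyl)oxy]-5-iodopent-4-enoate F1. The alkyne partner (Z)-hept-4-en-1-yne F2 is made from commercial (Z)-1-bromopent-2-ene and ethynylmagnesium bromide (CuCl cat., THF). Sonogashira coupling of F1 with F2 (Pd(PPh3)4, zerovalent palladium, CuI, Et3N, rt) gives ethyl (3R,4E,9Z)-3-[(tert-butyldimethylsilyl)oxy]dodeca-4,9-dien-6-ynoate F3. Semi-reduction of the conjugated alkyne with zinc dust activated by Cu(OAc)2 and AgNO3 in MeOH/H2O gives 12.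

Step 11 is at risk because heating the E,Z,Z-triene iodide with phosphine can isomerise the diene or ionise the allylic silyl ether, and the salt may be hard to purify. The fallback sets out from 14, with 17 as the source of a new aryl partner, and comes back at 29, replacing steps 10, 11 and 18. Dess–Martin oxidation of 14 gives 13, now isolated. Stork–Zhao olefination of 13 with (iodomethyl)triphenylphosphonium iodide (NaN(SiMe3)2, THF/DMPU, −78 °C) gives tert-butyl{[(1Z,4R,5E,7Z,10Z)-1-iodotrideca-1,5,7,10-tetraen-4-yl]oxy}dimethylsilane F4. Friedel–Crafts acylation of 17 with 5-bromopentanoyl chloride (AlCl3, CH2Cl2/PhNO2) gives 5-bromo-1-(2,4,6-trihydroxyphenyl)pentan-1-one F5. Silylation (TBSCl, imidazole, DMF) gives 5-bromo-1-{2,4,6-tris[(tert-butyldimethylsilyl)oxy]phenyl}pentan-1-one F6. Zinc insertion (Zn dust, LiCl, THF, 40 °C) gives (5-oxo-5-{2,4,6-tris[(tert-butyldimethylsilyl)oxy]phenyl}pentyl)zinc bromide F7, which tolerates the ketone. Negishi coupling of F7 with F4 (Pd(PPh3)4, THF, rt) proceeds with retention of the Z geometry and gives 29.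

Step 17 is at risk because the aqueous oxidative cleavage may strip the two aryl silyl ethers that flank the ketone or over-oxidise the electron-rich ring. The fallback sets out from 18 and comes back at 27, replacing steps 13–17. Aryllithium 22 (from 18 and n-BuLi) opens ε-caprolactone at −78 °C to give 6-hydroxy-1-[2,4,6-tris(methoxymethoxy)phenyl]hexan-1-one F8. Treatment with HCl in MeOH gives 6-hydroxy-1-(2,4,6-trihydroxyphenyl)hexan-1-one F9. Exhaustive silylation (TBSCl, imidazole, DMF) gives 6-[(tert-butyldimethylsilyl)oxy]-1-{2,4,6-tris[(tert-butyldimethylsilyl)oxy]phenyl}hexan-1-one F10. Pyridinium p-toluenesulfonate in MeOH at 0 °C cleaves only the primary alkyl silyl ether to give 6-hydroxy-1-{2,4,6-tris[(tert-butyldimethylsilyl)oxy]phenyl}hexan-1-one F11. Dess–Martin oxidation of F11 gives 27.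

**Further compounds**

F1 | step 5 | ethyl (3R,4E)-3-[(tert-butyldimethylsilyl)oxy]-5-iodopent-4-enoate | CCOC(=O)C[C@@H](O[Si](C)(C)C(C)(C)C)/C=C/I
F2 | step 5 | (Z)-hept-4-en-1-yne | CC/C=C\CC#C
F3 | step 5 | ethyl (3R,4E,9Z)-3-[(tert-butyldimethylsilyl)oxy]dodeca-4,9-dien-6-ynoate | CC/C=C\CC#C/C=C/[C@H](O[Si](C)(C)C(C)(C)C)CC(=O)OCC
F4 | step 11 | tert-butyl{[(1Z,4R,5E,7Z,10Z)-1-iodotrideca-1,5,7,10-tetraen-4-yl]oxy}dimethylsilane | CC/C=C\C/C=C\C=C\[C@H](O[Si](C)(C)C(C)(C)C)C/C=C\I
F5 | step 11 | 5-bromo-1-(2,4,6-trihydroxyphenyl)pentan-1-one | BrCCCCC(=O)c1c(O)cc(O)cc1O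
F6 | step 11 | 5-bromo-1-{2,4,6-tris[(tert-butyldimethylsilyl)oxy]phenyl}pentan-1-one | BrCCCCC(=O)c1c(O[Si](C)(C)C(C)(C)C)cc(O[Si](C)(C)C(C)(C)C)cc1O[Si](C)(C)C(C)(C)C
F7 | step 11 | (5-oxo-5-{2,4,6-tris[(tert-butyldimethylsilyl)oxy]phenyl}pentyl)zinc bromide | Br[Zn]CCCCC(=O)c1c(O[Si](C)(C)C(C)(C)C)cc(O[Si](C)(C)C(C)(C)C)cc1O[Si](C)(C)C(C)(C)C
F8 | step 17 | 6-hydroxy-1-[2,4,6-tris(methoxymethoxy)phenyl]hexan-1-one | OCCCCCC(=O)c1c(OCOC)cc(OCOC)cc1OCOC
F9 | step 17 | 6-hydroxy-1-(2,4,6-trihydroxyphenyl)hexan-1-one | OCCCCCC(=O)c1c(O)cc(O)cc1O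
F10 | step 17 | 6-[(tert-butyldimethylsilyl)oxy]-1-{2,4,6-tris[(tert-butyldimethylsilyl)oxy]phenyl}hexan-1-one | CC(C)(C)[Si](C)(C)OCCCCCC(=O)c1c(O[Si](C)(C)C(C)(C)C)cc(O[Si](C)(C)C(C)(C)C)cc1O[Si](C)(C)C(C)(C)C
F11 | step 17 | 6-hydroxy-1-{2,4,6-tris[(tert-butyldimethylsilyl)oxy]phenyl}hexan-1-one | OCCCCCC(=O)c1c(O[Si](C)(C)C(C)(C)C)cc(O[Si](C)(C)C(C)(C)C)cc1O[Si](C)(C)C(C)(C)C
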